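**Plan**

- Retrosynthetic cuts: the enone Cα–Cβ bond (aldol condensation with the chromene aldehyde), the C5–acetyl bond on the benzofuran (ortho-metalation), the C2–C3 bond of the dihydrofuran (carbene C–H alkylation) and the aryl O–CH2 bond (epoxide opening).
- Enabling feature: in the dihydrofuran ring C3 is an unsubstituted CH2 on arene carbon C3a and C2 is the ether carbon on O1, so C2–C3 corresponds to a benzylic carbene (the former aldehyde carbon) inserting into the O–CH2 group of an aryl 2-silyloxy-2-methylpropyl ether.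
- Forward order: ether chain onto 2,6-dihydroxybenzaldehyde, dihydrofuran ring by C2–C3 closure (the only ring made; the chromene is bought), acetyl group at C5, enone, deprotection.
- Stereochemistry: the single stereocentre C2 (R) is set in the ring closure by the chiral cavity of a divalent cobalt amidoporphyrin; the (E)-alkene follows from thermodynamic control in the aldol dehydration.
- Protecting groups: the phenol next to the carbene carbon is a silyl ether during the ring closure, because an O–CH2–O acetal there would offer competing hydrogens at the same 1,5 distance; it is exchanged for MOM afterwards to direct the lithiation.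

Key step: step 4

Assumption: 2,2-dimethyl-2H-chromene-6-carbaldehyde is bought, and of the two antipodes of the chiral porphyrin ligand (built from (S)- or (R)-2,2-dimethylcyclopropanecarboxamide) the one that leads to (R) at C2 is used.

**Route**

Step 1
Reactants: 1 2,6-dihydroxybenzaldehyde; 2 isobutylene oxide (2,2-dimethyloxirane)
Product: 3 2-hydroxy-6-(2-hydroxy-2-methylpropoxy)benzaldehyde
Conditions: 2 (1.3 equiv), K2CO3 (0.3 equiv), DMF, 80 °C, sealed tube
Reagents that add atoms: isobutylene oxide 2, CC1(C)CO1
Why: Base-catalysed phenol epoxide ring-opening (SN2 at the unsubstituted CH2 of the epoxide) should give the 2-hydroxy-2-methylpropyl ether, and the remaining phenol, held in a hydrogen bond to the aldehyde, should resist a second alkylation.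

Step 2
Reactants: 3 2-hydroxy-6-(2-hydroxy-2-methylpropoxy)benzaldehyde
Product: 5 2-(tert-butyldimethylsilyloxy)-6-[2-(tert-butyldimethylsilyloxy)-2-methylpropoxy]benzaldehyde, via aryl mono-silyl ether 4 (not isolated)
Conditions: TBSOTf (2.4 equiv), 2,6-lutidine (3.5 equiv), CH2Cl2, 0 °C → rt
Reagents that add atoms: tert-butyldimethylsilyl trifluoromethanesulfonate (TBSOTf), CC(C)(C)[Si](C)(C)OS(=O)(=O)C(F)(F)F
Why: Silyl triflate silylation is reactive enough to cap first the phenol and then the hindered tertiary alcohol in one operation, while the non-enolisable aldehyde is left alone.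

Step 3
Reactants: 5 2-(tert-butyldimethylsilyloxy)-6-[2-(tert-butyldimethylsilyloxy)-2-methylpropoxy]benzaldehyde; 6 tosylhydrazide (4-methylbenzenesulfonohydrazide)
Product: 7 (E)-N'-{2-(tert-butyldimethylsilyloxy)-6-[2-(tert-butyldimethylsilyloxy)-2-methylpropoxy]benzylidene}-4-methylbenzenesulfonohydrazide
Conditions: 6 (1.05 equiv), MeOH/CH2Cl2, rt
Reagents that add atoms: tosylhydrazide 6, Cc1ccc(S(=O)(=O)NN)cc1
Why: N-Tosylhydrazone formation by condensation of the aldehyde with the sulfonyl hydrazide proceeds without added acid or base, should give the (E)-hydrazone and spares both silyl ethers.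

Step 4
Reactants: 7 (E)-N'-{2-(tert-butyldimethylsilyloxy)-6-[2-(tert-butyldimethylsilyloxy)-2-methylpropoxy]benzylidene}-4-methylbenzenesulfonohydrazide
Product: 9 (R)-4-(tert-butyldimethylsilyloxy)-2-[2-(tert-butyldimethylsilyloxy)propan-2-yl]-2,3-dihydrobenzofuran, via aryldiazomethane 8 (not isolated)
Conditions: [Co(3,5-DitBu-ChenPhyrin)] (3 mol %), Cs2CO3 (2 equiv), 1,4-dioxane, 40 °C, N2
Reagents that add atoms: none
Why: Carbonate deprotonates the hydrazone, which loses toluenesulfinate and releases the aryldiazomethane slowly; divalent cobalt takes it up with loss of N2 as an alpha-cobalt benzyl radical (cobalt now trivalent), this abstracts a hydrogen from the OCH2 group through a six-membered transition state, and the alpha-alkoxy radical then displaces cobalt from the benzylic carbon to form C2–C3 and return the divalent catalyst. The closest known reaction type is the enantioselective cobalt-porphyrin metalloradical 1,5-C–H alkylation with diazo compounds released in situ from sulfonylhydrazones, which closes five-membered N- and O-heterocycles, alongside donor-carbene C–H insertions into aryl ether O–CH2 groups that give 2,3-dihydrobenzofurans; the ether CH2 used here is flanked by a quaternary carbon and is a more hindered member of that class. The dihydrofuran ring closes by 5-exo-tet homolytic substitution at the cobalt-bearing benzylic carbon. The C2 stereocentre is under catalyst control: the planar alpha-alkoxy radical is held in the chiral cavity of the amidoporphyrin and bonds through one face, so the ligand antipode fixes (R). The step needs site selectivity and suppression of carbene dimerisation or azine formation: the silyl ether on the other ortho oxygen has no C–H at the 1,5 position (its Si–CH3 hydrogens are one atom further and unactivated), and the low standing diazo concentration together with the one-electron character of the catalyst disfavours dimerisation.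

Step 5
Reactants: 9 (R)-4-(tert-butyldimethylsilyloxy)-2-[2-(tert-butyldimethylsilyloxy)propan-2-yl]-2,3-dihydrobenzofuran
Product: 11 (R)-2-[2-(tert-butyldimethylsilyloxy)propan-2-yl]-4-(methoxymethoxy)-2,3-dihydrobenzofuran, via free phenol 10 (not isolated)
Conditions: TBAF (1.1 equiv), THF, 0 °C; then MOMCl (1.5 equiv), 0 °C → rt
Reagents that add atoms: chloromethyl methyl ether (MOMCl), COCCl
Why: One-pot fluoride desilylation and Williamson-type etherification: the aryl silyl ether should cleave within minutes at 0 °C while the hindered tertiary alkyl silyl ether stays, and the tetrabutylammonium phenoxide is alkylated in situ by MOMCl.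

Step 6
Reactants: 11 (R)-2-[2-(tert-butyldimethylsilyloxy)propan-2-yl]-4-(methoxymethoxy)-2,3-dihydrobenzofuran
Product: 14 (R)-1-{2-[2-(tert-butyldimethylsilyloxy)propan-2-yl]-4-(methoxymethoxy)-2,3-dihydrobenzofuran-5-yl}ethan-1-one, via aryllithium 12 (not isolated), via lithium hemiaminal adduct 13 (not isolated)
Conditions: s-BuLi (1.2 equiv), TMEDA (1.2 equiv), THF, −78 °C; then MeC(O)N(OMe)Me (1.5 equiv), −78 → 0 °C; aq NH4Cl
Reagents that add atoms: N-methoxy-N-methylacetamide, CC(=O)N(C)OC
Why: Directed ortho-metalation: the MOM acetal should steer deprotonation to C5, its only free ortho position, in preference to C7 beside the weaker ring-ether donor, and the aryllithium adds only once to the Weinreb amide because the chelated tetrahedral adduct survives until the quench.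

Step 7
Reactants: 14 (R)-1-{2-[2-(tert-butyldimethylsilyloxy)propan-2-yl]-4-(methoxymethoxy)-2,3-dihydrobenzofuran-5-yl}ethan-1-one; 15 2,2-dimethyl-2H-chromene-6-carbaldehyde
Product: 17 (E)-1-{(R)-2-[2-(tert-butyldimethylsilyloxy)propan-2-yl]-4-(methoxymethoxy)-2,3-dihydrobenzofuran-5-yl}-3-(2,2-dimethyl-2H-chromen-6-yl)prop-2-en-1-one, via aldol adduct 16 (not isolated)
Conditions: 15 (1.1 equiv), KOH (3 equiv), EtOH, 0 °C → rt
Reagents that add atoms: 2,2-dimethyl-2H-chromene-6-carbaldehyde 15, CC1(C)C=Cc2cc(C=O)ccc2O1
Why: Claisen–Schmidt condensation: the methyl ketone enolate adds to the non-enolisable aldehyde and the aldol eliminates under the basic conditions to the conjugated (E)-enone, the acetal and the silyl ether both being base-stable.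

Step 8
Reactants: 17 (E)-1-{(R)-2-[2-(tert-butyldimethylsilyloxy)propan-2-yl]-4-(methoxymethoxy)-2,3-dihydrobenzofuran-5-yl}-3-(2,2-dimethyl-2H-chromen-6-yl)prop-2-en-1-one
Product: 19 (E)-1-[(2R)-4-hydroxy-2-(2-hydroxypropan-2-yl)-2,3-dihydrobenzofuran-5-yl]-3-(2,2-dimethyl-2H-chromen-6-yl)prop-2-en-1-one, via phenol silyl ether 18 (not isolated)
Conditions: HCl (1.25 M in MeOH), THF, rt → 40 °C
Reagents that add atoms: none
Why: Acid-catalysed methanolysis (acetal exchange, then silyl ether solvolysis) should remove the carbonyl-chelated aryl MOM ether quickly and the tertiary silyl ether more slowly, under conditions mild enough to leave the C2 ether stereocentre, the chromene and the enone untouched.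

**Compound list**

1 | 2,6-dihydroxybenzaldehyde | O=Cc1c(O)cccc1O | starting material
2 | isobutylene oxide (2,2-dimethyloxirane) | CC1(C)CO1 | starting material
3 | 2-hydroxy-6-(2-hydroxy-2-methylpropoxy)benzaldehyde | CC(C)(O)COc1cccc(O)c1C=O | intermediate
4 | 2-(tert-butyldimethylsilyloxy)-6-(2-hydroxy-2-methylpropoxy)benzaldehyde (not isolated) | CC(C)(O)COc1cccc(O[Si](C)(C)C(C)(C)C)c1C=O | intermediate
5 | 2-(tert-butyldimethylsilyloxy)-6-[2-(tert-butyldimethylsilyloxy)-2-methylpropoxy]benzaldehyde | CC(C)(C)[Si](C)(C)OC(C)(C)COc1cccc(O[Si](C)(C)C(C)(C)C)c1C=O | intermediate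
6 | tosylhydrazide (4-methylbenzenesulfonohydrazide) | Cc1ccc(S(=O)(=O)NN)cc1 | starting material
7 | (E)-N'-{2-(tert-butyldimethylsilyloxy)-6-[2-(tert-butyldimethylsilyloxy)-2-methylpropoxy]benzylidene}-4-methylbenzenesulfonohydrazide | Cc1ccc(cc1)S(=O)(=O)N/N=C/c1c(O[Si](C)(C)C(C)(C)C)cccc1OCC(C)(C)O[Si](C)(C)C(C)(C)C | intermediate
8 | 1-(diazomethyl)-2-(tert-butyldimethylsilyloxy)-6-[2-(tert-butyldimethylsilyloxy)-2-methylpropoxy]benzene (not isolated) | [N-]=[N+]=Cc1c(O[Si](C)(C)C(C)(C)C)cccc1OCC(C)(C)O[Si](C)(C)C(C)(C)C | intermediate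
9 | (R)-4-(tert-butyldimethylsilyloxy)-2-[2-(tert-butyldimethylsilyloxy)propan-2-yl]-2,3-dihydrobenzofuran | CC(C)(C)[Si](C)(C)Oc1cccc2c1C[C@H](C(C)(C)O[Si](C)(C)C(C)(C)C)O2 | intermediate
10 | (R)-2-[2-(tert-butyldimethylsilyloxy)propan-2-yl]-2,3-dihydrobenzofuran-4-ol, present as its tetrabutylammonium phenoxide (not isolated) | Oc1cccc2c1C[C@H](C(C)(C)O[Si](C)(C)C(C)(C)C)O2 | intermediate
11 | (R)-2-[2-(tert-butyldimethylsilyloxy)propan-2-yl]-4-(methoxymethoxy)-2,3-dihydrobenzofuran | COCOc1cccc2c1C[C@H](C(C)(C)O[Si](C)(C)C(C)(C)C)O2 | intermediate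
12 | 5-lithio derivative of 11 (not isolated) | COCOc1c([Li])ccc2c1C[C@H](C(C)(C)O[Si](C)(C)C(C)(C)C)O2 | intermediate
13 | lithium alkoxide of the N-methoxy-N-methyl hemiaminal at C5, mixture at the new carbon (not isolated) | COCOc1c(C(C)(O[Li])N(C)OC)ccc2c1C[C@H](C(C)(C)O[Si](C)(C)C(C)(C)C)O2 | intermediate
14 | (R)-1-{2-[2-(tert-butyldimethylsilyloxy)propan-2-yl]-4-(methoxymethoxy)-2,3-dihydrobenzofuran-5-yl}ethan-1-one | COCOc1c(C(C)=O)ccc2c1C[C@H](C(C)(C)O[Si](C)(C)C(C)(C)C)O2 | intermediate
15 | 2,2-dimethyl-2H-chromene-6-carbaldehyde | CC1(C)C=Cc2cc(C=O)ccc2O1 | starting material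
16 | 3-hydroxy-3-(2,2-dimethyl-2H-chromen-6-yl)-1-aryl-propan-1-one aldol adduct of 14 and 15, mixture at the carbinol (not isolated) | COCOc1c(C(=O)CC(O)c3ccc4OC(C)(C)C=Cc4c3)ccc2c1C[C@H](C(C)(C)O[Si](C)(C)C(C)(C)C)O2 | intermediate
17 | (E)-1-{(R)-2-[2-(tert-butyldimethylsilyloxy)propan-2-yl]-4-(methoxymethoxy)-2,3-dihydrobenzofuran-5-yl}-3-(2,2-dimethyl-2H-chromen-6-yl)prop-2-en-1-one | COCOc1c(C(=O)/C=C/c3ccc4OC(C)(C)C=Cc4c3)ccc2c1C[C@H](C(C)(C)O[Si](C)(C)C(C)(C)C)O2 | intermediate
18 | (E)-1-{(R)-2-[2-(tert-butyldimethylsilyloxy)propan-2-yl]-4-hydroxy-2,3-dihydrobenzofuran-5-yl}-3-(2,2-dimethyl-2H-chromen-6-yl)prop-2-en-1-one (not isolated) | Oc1c(C(=O)/C=C/c3ccc4OC(C)(C)C=Cc4c3)ccc2c1C[C@H](C(C)(C)O[Si](C)(C)C(C)(C)C)O2 | intermediate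
19 | (E)-1-[(2R)-4-hydroxy-2-(2-hydroxypropan-2-yl)-2,3-dihydrobenzofuran-5-yl]-3-(2,2-dimethyl-2H-chromen-6-yl)prop-2-en-1-one (CNP0302034.2) | CC1(C)C=Cc2cc(/C=C/C(=O)c3ccc4c(c3O)C[C@H](C(C)(C)O)O4)ccc2O1 | target

**Summary**

Total step count: 8. Longest linear sequence: 8 steps (1 → 19); aldehyde 15 enters at step 7.

Steps most likely to fail:

1. Step 4. Hydrogen abstraction from the OCH2 group may be slowed by the neighbouring quaternary carbon, so that azine formation or carbene dimerisation, base-induced loss of the aryl silyl ether, or poor face selectivity in the ring closure takes over. The fallback sets out from 1 and comes back at 9, placing the C2 stereocentre by asymmetric hydrogenation of a benzofuran. O-Alkylation of 1 with ethyl bromoacetate and in situ aldol condensation–dehydration (K2CO3, DMF, 100 °C, Rap–Stoermer-type) should give ethyl 4-hydroxybenzofuran-2-carboxylate F1. Excess MeMgBr (THF, 0 °C) should convert the ester into 2-(4-hydroxybenzofuran-2-yl)propan-2-ol F2. TBSOTf/2,6-lutidine should then give 4-(tert-butyldimethylsilyloxy)-2-[2-(tert-butyldimethylsilyloxy)propan-2-yl]benzofuran F3. Enantioselective hydrogenation of the furan C2=C3 bond (H2, [Ru(cod)(2-methylallyl)2], chiral N-heterocyclic carbene precursor SINpEt·HBF4, KOtBu, hexane) would deliver 9.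

2. Step 6. Lithiation may go to C7 beside the ring oxygen or to the benzylic C3 (with ring-opening by beta-elimination), and the aryllithium may enolise the Weinreb amide instead of adding to it. The fallback sets out from 9 and comes back at 18, using electrophilic ortho-formylation of the magnesium phenoxide in place of metalation. TBAF (THF, 0 °C) cleaves the aryl silyl ether and phenol 10 is isolated. MgCl2, Et3N and paraformaldehyde in MeCN at reflux (Casnati–Skattebøl formylation) should formylate the only free ortho position to give (R)-2-[2-(tert-butyldimethylsilyloxy)propan-2-yl]-4-hydroxy-2,3-dihydrobenzofuran-5-carbaldehyde F4. MeMgBr (2.5 equiv, THF, 0 °C) should give the 5-(1-hydroxyethyl) phenol F5, and MnO2 (CH2Cl2, rt) should oxidise it to (R)-1-{2-[2-(tert-butyldimethylsilyloxy)propan-2-yl]-4-hydroxy-2,3-dihydrobenzofuran-5-yl}ethan-1-one F6. Claisen–Schmidt condensation of this 2'-hydroxyacetophenone with 15 (KOH, EtOH) gives 18, which then needs only the silyl ether cleavage of step 8.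

3. Step 8. Cleavage of the tertiary silyl ether may lag behind, and the longer acid exposure may bring on conjugate cyclisation of the 2'-hydroxychalcone to the flavanone, addition of methanol to the chromene double bond, or ionisation next to the tertiary carbinol. The fallback sets out from 14 and comes back at 19, moving the acid step ahead of the condensation so that only the robust acetophenone meets acid. HCl in MeOH (40 °C) should convert 14 into (R)-1-[4-hydroxy-2-(2-hydroxypropan-2-yl)-2,3-dihydrobenzofuran-5-yl]ethan-1-one F7. Claisen–Schmidt condensation of this unprotected 2'-hydroxyacetophenone with 15 (KOH, EtOH, rt) would then give 19 directly.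

Further compounds
F1 | step 4 | ethyl 4-hydroxybenzofuran-2-carboxylate | CCOC(=O)c1cc2c(O)cccc2o1
F2 | step 4 | 2-(4-hydroxybenzofuran-2-yl)propan-2-ol | CC(C)(O)c1cc2c(O)cccc2o1
F3 | step 4 | 4-(tert-butyldimethylsilyloxy)-2-[2-(tert-butyldimethylsilyloxy)propan-2-yl]benzofuran | CC(C)(C)[Si](C)(C)OC(C)(C)c1cc2c(O[Si](C)(C)C(C)(C)C)cccc2o1
F4 | step 6 | (R)-2-[2-(tert-butyldimethylsilyloxy)propan-2-yl]-4-hydroxy-2,3-dihydrobenzofuran-5-carbaldehyde | O=Cc1ccc2c(c1O)C[C@H](C(C)(C)O[Si](C)(C)C(C)(C)C)O2
F5 | step 6 | (2R)-2-[2-(tert-butyldimethylsilyloxy)propan-2-yl]-5-(1-hydroxyethyl)-2,3-dihydrobenzofuran-4-ol, mixture at the carbinol | CC(O)c1ccc2c(c1O)C[C@H](C(C)(C)O[Si](C)(C)C(C)(C)C)O2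
F6 | step 6 | (R)-1-{2-[2-(tert-butyldimethylsilyloxy)propan-2-yl]-4-hydroxy-2,3-dihydrobenzofuran-5-yl}ethan-1-one | CC(=O)c1ccc2c(c1O)C[C@H](C(C)(C)O[Si](C)(C)C(C)(C)C)O2
F7 | step 8 | (R)-1-[4-hydroxy-2-(2-hydroxypropan-2-yl)-2,3-dihydrobenzofuran-5-yl]ethan-1-one | CC(=O)c1ccc2c(c1O)C[C@H](C(C)(C)O)O2
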